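**Assumption:** the target has no stereocentre (it is achiral), so no stereocontrol is needed; 1 and 9 are taken as catalogue chemicals.

## Retrosynthetic overview
1. Cut the depside at the aryl ester C–O bond: B-ring acid 8 plus olivetolic acid 9, used unprotected (its CO2H/2-OH pair is masked in the flask as a spiro borate).
2. 8 ⇐ 6 (chelation-controlled O-demethylation) ⇐ 5 (aldehyde oxidation) ⇐ 3 (formylation at the only ring position left; both C–H are equivalent by symmetry).
3. 3 ⇐ olivetol dimethyl ether 1 (ortho-lithiation/chlorination between the two OMe groups fixes the Cl position).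
4. No ring is built: both benzene rings are bought intact (1 and 9); the ester C–O bond is made last.

## Route

Step 1
Reactants: 1 1,3-dimethoxy-5-pentylbenzene (olivetol dimethyl ether)
Product: 3 2-chloro-1,3-dimethoxy-5-pentylbenzene, via aryllithium 2 (not isolated)
Conditions: n-BuLi (1.2 eq), THF, 0 °C → rt, 2 h; then C2Cl6 (1.3 eq), THF, –78 °C → rt
Reagents that add atoms: hexachloroethane, ClC(Cl)(Cl)C(Cl)(Cl)Cl
Why: Directed ortho-metalation – the C–H flanked by both OMe groups is the most acidic and best-coordinated site, and electrophilic Cl transfer from C2Cl6 to the aryllithium puts Cl regiospecifically between the two oxygens.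

Step 2
Reactants: 3 2-chloro-1,3-dimethoxy-5-pentylbenzene
Product: 5 3-chloro-2,4-dimethoxy-6-pentylbenzaldehyde, via chloro ether adduct 4 (not isolated)
Conditions: Cl2CHOMe (1.5 eq), TiCl4 (2.2 eq), CH2Cl2, –78 → 0 °C; then ice/1 M HCl
Reagents that add atoms: dichloromethyl methyl ether, COC(Cl)Cl; water, O
Why: Rieche formylation (Friedel–Crafts type) – the two remaining ring C–H are identical by symmetry and each is ortho/para to the OMe groups, so only one aldehyde can form, and the α-chloro ether is hydrolysed on work-up.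

Step 3
Reactants: 5 3-chloro-2,4-dimethoxy-6-pentylbenzaldehyde
Product: 6 3-chloro-2,4-dimethoxy-6-pentylbenzoic acid
Conditions: NaClO2, NaH2PO4, 2-methyl-2-butene, t-BuOH/THF/H2O, 0 °C → rt
Reagents that add atoms: sodium chlorite, [Na+].[O-]Cl=O
Why: Pinnick (Lindgren) oxidation – chlorous acid oxidises the hindered aryl aldehyde to the acid without touching ring, ethers or aryl chloride, while the alkene traps the hypochlorite by-product.

Step 4
Reactants: 6 3-chloro-2,4-dimethoxy-6-pentylbenzoic acid
Product: 8 3-chloro-2-hydroxy-4-methoxy-6-pentylbenzoic acid, via boron chelate 7 (not isolated)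
Conditions: BCl3 (2.5 eq, 1 M in CH2Cl2), CH2Cl2, –78 → 0 °C; then ice/H2O
Reagents that add atoms: none
Why: Chelation-controlled Lewis-acid ether cleavage – BCl3 binds the carboxyl group and the adjacent, twisted 2-OMe in a six-membered chelate and chloride removes only that methyl, while the unchelated 4-OMe survives at low temperature.

Step 5
Reactants: 8 3-chloro-2-hydroxy-4-methoxy-6-pentylbenzoic acid; 9 2,4-dihydroxy-6-pentylbenzoic acid (olivetolic acid)
Product: 13 4-[(3-chloro-2-hydroxy-4-methoxy-6-pentylbenzoyl)oxy]-2-hydroxy-6-pentylbenzoic acid, via acid chloride 10 (not isolated), via spiro borate salt 11 (not isolated), via acylated borate salt 12 (not isolated)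
Conditions: (i) 8, (COCl)2 (1.2 eq), cat. DMF, CH2Cl2, 0 °C → rt, evaporate; (ii) 9, B(OMe)3 (0.5 eq), i-Pr2NEt (0.5 eq), THF, 50 °C, strip MeOH with PhMe; (iii) add 10 slowly to 11, i-Pr2NEt (1.2 eq), THF, –20 °C → rt; (iv) 1 M aq. HCl, rt, 30 min
Reagents that add atoms: none
Why: Proposed new method: borate-templated, protecting-group-free depside coupling – two molecules of 9 are tied up through CO2H and 2-OH as the spiro bis(salicylato)borate 11 (a complex type well known for salicylic acid), which removes the carboxylate as nucleophile and as acyl donor (no mixed anhydride, no self-condensation) and leaves only the 4-OH to take the hindered salicyloyl chloride 10 by amine-mediated acyl transfer (dissociative, acylium-like for this 2,6-disubstituted donor, whose own 2-OH is hydrogen-bonded and flanked by Cl), after which dilute acid cleaves only the B–O bonds of 12 and leaves the aryl ester intact; closest known reaction types are pyridine/Schotten–Baumann acylation of phenols by salicyloyl chlorides, the TFAA depside coupling with benzyl-protected acceptors, and boronate esters as transient masks in carbohydrate acylation.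

## Compound list
1 | 1,3-dimethoxy-5-pentylbenzene (olivetol dimethyl ether) | CCCCCc1cc(OC)cc(OC)c1 | starting material
2 | (2,6-dimethoxy-4-pentylphenyl)lithium (not isolated) | CCCCCc1cc(OC)c([Li])c(OC)c1 | intermediate
3 | 2-chloro-1,3-dimethoxy-5-pentylbenzene | CCCCCc1cc(OC)c(Cl)c(OC)c1 | intermediate
4 | 3-chloro-1-[chloro(methoxy)methyl]-2,4-dimethoxy-6-pentylbenzene (racemic, held as its TiCl4 complex, not isolated) | CCCCCc1cc(OC)c(Cl)c(OC)c1C(Cl)OC | intermediate
5 | 3-chloro-2,4-dimethoxy-6-pentylbenzaldehyde | CCCCCc1cc(OC)c(Cl)c(OC)c1C=O | intermediate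
6 | 3-chloro-2,4-dimethoxy-6-pentylbenzoic acid | CCCCCc1cc(OC)c(Cl)c(OC)c1C(=O)O | intermediate
7 | 2,8-dichloro-7-methoxy-5-pentyl-4H-1,3,2-benzodioxaborinin-4-one (not isolated) | CCCCCc1cc(OC)c(Cl)c2OB(Cl)OC(=O)c12 | intermediate
8 | 3-chloro-2-hydroxy-4-methoxy-6-pentylbenzoic acid | CCCCCc1cc(OC)c(Cl)c(O)c1C(=O)O | intermediate
9 | 2,4-dihydroxy-6-pentylbenzoic acid (olivetolic acid) | CCCCCc1cc(O)cc(O)c1C(=O)O | starting material
10 | 3-chloro-2-hydroxy-4-methoxy-6-pentylbenzoyl chloride (not isolated) | CCCCCc1cc(OC)c(Cl)c(O)c1C(Cl)=O | intermediate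
11 | N-ethyl-N-isopropylpropan-2-aminium bis[4-hydroxy-2-oxido-6-pentylbenzoato(2–)]borate (spiro borate of two molecules of 9, racemic at boron, not isolated) | CCCCCc1cc(O)cc2O[B-]3(OC(=O)c12)OC(=O)c1c(CCCCC)cc(O)cc1O3.CC[NH+](C(C)C)C(C)C | intermediate
12 | N-ethyl-N-isopropylpropan-2-aminium bis{4-[(3-chloro-2-hydroxy-4-methoxy-6-pentylbenzoyl)oxy]-2-oxido-6-pentylbenzoato(2–)}borate (spiro borate of two molecules of 13, racemic at boron, not isolated) | CCCCCc1cc(OC(=O)c4c(CCCCC)cc(OC)c(Cl)c4O)cc2O[B-]3(OC(=O)c12)OC(=O)c1c(CCCCC)cc(OC(=O)c4c(CCCCC)cc(OC)c(Cl)c4O)cc1O3.CC[NH+](C(C)C)C(C)C | intermediate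
13 | 4-[(3-chloro-2-hydroxy-4-methoxy-6-pentylbenzoyl)oxy]-2-hydroxy-6-pentylbenzoic acid (CNP0310773.0) | CCCCCc1cc(OC(=O)c2c(CCCCC)cc(OC)c(Cl)c2O)cc(O)c1C(=O)O | target

## Summary
Total step count: 5.
Longest linear sequence: 5 steps (1 → 3 → 5 → 6 → 8 → 13; 9 enters in the last step).

Steps most likely to fail:

**Step 5 (proposed new coupling).** The risks are incomplete borate formation, slow acylation of the borate-bound phenol, or oligomers from the acid chloride. The fallback is the established protected-acceptor depside synthesis. It sets out from 9 (with 8) and comes back at 13. Alkylate 9 at the carboxylate only (BnBr, KHCO3, DMF, rt) to give benzyl 2,4-dihydroxy-6-pentylbenzoate F1. Activate 8 with trifluoroacetic anhydride in dry toluene as 3-chloro-2-hydroxy-4-methoxy-6-pentylbenzoic trifluoroacetic anhydride F2 (not isolated), which acylates the free 4-OH of F1 at rt (the 2-OH is hydrogen-bonded to the ester). This gives benzyl 4-[(3-chloro-2-hydroxy-4-methoxy-6-pentylbenzoyl)oxy]-2-hydroxy-6-pentylbenzoate F3. Brief hydrogenolysis (H2 1 atm, 10% Pd/C, EtOAc, rt, stopped after one equivalent of H2 to keep the aryl chloride) gives 13. This costs two extra steps.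

**Step 4 (BCl3 on the free acid).** The risks are loss of the 4-OMe as well, or protodecarboxylation of the electron-rich acid. The fallback demethylates at the aldehyde stage, where chelation-controlled cleavage is best established, and oxidises afterwards. It sets out from 5 and comes back at 8, replacing steps 3 and 4. Treat 5 with BCl3 (CH2Cl2, –78 → 0 °C) to form the O,O-chelated dichloroboron complex of 3-chloro-2-hydroxy-4-methoxy-6-pentylbenzaldehyde F4 (not isolated). Aqueous work-up hydrolyses it to 3-chloro-2-hydroxy-4-methoxy-6-pentylbenzaldehyde F5. Oxidation with NaClO2/sulfamic acid (aq. dioxane, rt) gives 8.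

**Step 2 (Rieche formylation).** The risks are sluggish reaction at the position flanked by pentyl and OMe on the chloro-deactivated ring, or TiCl4-induced ether cleavage. The fallback replaces electrophilic formylation/oxidation by halogenation and halogen–metal exchange/carboxylation. It sets out from 3 and comes back at 6, replacing steps 2 and 3. Brominate the single kind of ring position (NBS, MeCN, rt) to give 1-bromo-3-chloro-2,4-dimethoxy-6-pentylbenzene F6. Bromine–lithium exchange (n-BuLi, THF, –78 °C, aryl chloride untouched) gives (3-chloro-2,4-dimethoxy-6-pentylphenyl)lithium F7 (not isolated). Quench with CO2 and acidify to obtain 6.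

Further compounds
F1 | step 5 | benzyl 2,4-dihydroxy-6-pentylbenzoate | CCCCCc1cc(O)cc(O)c1C(=O)OCc1ccccc1
F2 | step 5 | 3-chloro-2-hydroxy-4-methoxy-6-pentylbenzoic trifluoroacetic anhydride | CCCCCc1cc(OC)c(Cl)c(O)c1C(=O)OC(=O)C(F)(F)F
F3 | step 5 | benzyl 4-[(3-chloro-2-hydroxy-4-methoxy-6-pentylbenzoyl)oxy]-2-hydroxy-6-pentylbenzoate | CCCCCc1cc(OC(=O)c2c(CCCCC)cc(OC)c(Cl)c2O)cc(O)c1C(=O)OCc1ccccc1
F4 | step 4 | O,O-chelated dichloroboron complex of 3-chloro-2-hydroxy-4-methoxy-6-pentylbenzaldehyde | CCCCCc1cc(OC)c(Cl)c2O[B-](Cl)(Cl)[O+]=Cc12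
F5 | step 4 | 3-chloro-2-hydroxy-4-methoxy-6-pentylbenzaldehyde | CCCCCc1cc(OC)c(Cl)c(O)c1C=O
F6 | step 2 | 1-bromo-3-chloro-2,4-dimethoxy-6-pentylbenzene | CCCCCc1cc(OC)c(Cl)c(OC)c1Br
F7 | step 2 | (3-chloro-2,4-dimethoxy-6-pentylphenyl)lithium | CCCCCc1cc(OC)c(Cl)c(OC)c1[Li]
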